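Retrosynthesis: the two acyl C–O bonds of the 4-hydroxybenzoates are cut first (at O–C9, the CH2 on C3, and at O–C9', the end of the propenyl chain), then the aryl–alkenyl bond C5–C7', then O1–C2 and C2–C3 of the dihydrofuran ring (ring B).
Forward: the bromoguaiacol ring (ring A, as an ortho-quinone methide) and the syringyl ring (ring C, as a benzylic sulfonium ylide) are joined in a [4+1] annulation that closes ring B; the propenol chain is then attached at C5, the silyl groups are removed, and both esters are made last.
Enabling feature: the only aliphatic hydroxyls are two primary ones, C9–OH one carbon from the C3 stereocentre of ring B and the allylic C9'–OH on the side chain of ring A, beside three phenols (ring C and the two benzoate rings); a lipase esterifies only the primary alcohols and reads the configuration at C3 through C9–OH.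
Stereochemistry: the trans C2/C3 relationship comes from the annulation (racemic); the absolute (2S,3R) configuration comes from the lipase, which esterifies C9–OH of one enantiomer only; the E alkene comes from the boronate.
Key step: step 12

Assumption: Burkholderia cepacia lipase is taken to acylate the C9 hydroxyl of the (2S,3R) enantiomer faster than that of its mirror image; the sense has to be confirmed on the first run. Racemic compounds are drawn as the (2S,3R) enantiomer.

Step 1
Reactants: 1 5-bromo-2-hydroxy-3-methoxybenzaldehyde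
Product: 2 4-bromo-2-ethenyl-6-methoxyphenol
Conditions: Ph3PCH3Br (2.5 equiv), KOtBu (2.5 equiv), THF, 0 °C to rt
Reagents that add atoms: methyltriphenylphosphonium bromide, C[P+](c1ccccc1)(c1ccccc1)c1ccccc1.[Br-]
Why: Wittig methylenation with the non-stabilised ylide in excess, one equivalent of base merely holding the phenol as its phenoxide, is the usual way from salicylaldehydes to 2-vinylphenols and creates no stereocentre.

Step 2
Reactants: 2 4-bromo-2-ethenyl-6-methoxyphenol
Product: 3 rac-1-(5-bromo-2-hydroxy-3-methoxyphenyl)ethane-1,2-diol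
Conditions: OsO4 (2 mol %), NMO, acetone/H2O, rt
Reagents that add atoms: osmium tetroxide, O=[Os](=O)(=O)=O; N-methylmorpholine N-oxide, C[N+]1([O-])CCOCC1; water, O
Why: Catalytic syn-dihydroxylation of the electron-rich styrene by OsO4, with NMO restoring octavalent osmium, should leave aryl bromide and phenol untouched, and the racemic carbinol centre it creates is erased again in the quinone methide of step 8.

Step 3
Reactants: 3 rac-1-(5-bromo-2-hydroxy-3-methoxyphenyl)ethane-1,2-diol
Product: 4 rac-4-bromo-2-{1-hydroxy-2-[(triisopropylsilyl)oxy]ethyl}-6-methoxyphenol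
Conditions: TIPSCl (1.05 equiv), imidazole, CH2Cl2, 0 °C
Reagents that add atoms: chlorotriisopropylsilane, CC(C)[Si](Cl)(C(C)C)C(C)C
Why: Silyl ether formation is sterically governed, so one equivalent of bulky TIPSCl should take the primary hydroxyl in preference to the secondary benzylic alcohol and to the phenol flanked by OMe and the branched side chain, and the TIPS ether is robust enough for the acid of step 4.

Step 4
Reactants: 4 rac-4-bromo-2-{1-hydroxy-2-[(triisopropylsilyl)oxy]ethyl}-6-methoxyphenol
Product: 5 rac-4-bromo-2-methoxy-6-{1-[(4-methylphenyl)sulfonyl]-2-[(triisopropylsilyl)oxy]ethyl}phenol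
Conditions: p-TolSO2H (1.5 equiv), CH2Cl2, rt
Reagents that add atoms: 4-methylbenzenesulfinic acid, Cc1ccc(S(=O)O)cc1
Why: Acid-promoted substitution of an ortho-hydroxybenzylic alcohol by a sulfinic acid (SN1 through the protonated ortho-quinone methide, with S-alkylation of the sulfinate) is the standard entry to 2-(1-sulfonylalkyl)phenols, the bench-stable quinone methide precursors.

Step 5
Reactants: 6 syringaldehyde (4-hydroxy-3,5-dimethoxybenzaldehyde)
Product: 7 3,5-dimethoxy-4-[(triisopropylsilyl)oxy]benzaldehyde
Conditions: TIPSCl, imidazole, DMF, rt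
Reagents that add atoms: chlorotriisopropylsilane, CC(C)[Si](Cl)(C(C)C)C(C)C
Why: Silylation of the acidic phenol gives a TIPS ether shielded by both methoxy groups, which should withstand Cs2CO3 and aqueous K3PO4 later and keeps the benzylic sulfonium salt from collapsing to a para-quinone methide.

Step 6
Reactants: 7 3,5-dimethoxy-4-[(triisopropylsilyl)oxy]benzaldehyde
Product: 8 {3,5-dimethoxy-4-[(triisopropylsilyl)oxy]phenyl}methanol
Conditions: NaBH4, MeOH, 0 °C
Reagents that add atoms: none
Why: Borohydride reduction of an aromatic aldehyde to the benzylic alcohol leaves the aryl silyl ether intact at 0 °C.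

Step 7
Reactants: 8 {3,5-dimethoxy-4-[(triisopropylsilyl)oxy]phenyl}methanol
Product: 10 1-{3,5-dimethoxy-4-[(triisopropylsilyl)oxy]benzyl}tetrahydrothiophenium bromide, via benzyl bromide 9 (not isolated)
Conditions: PBr3, CH2Cl2, 0 °C; then tetrahydrothiophene, acetone, rt
Reagents that add atoms: phosphorus tribromide, BrP(Br)Br; tetrahydrothiophene, C1CCSC1
Why: PBr3 converts the electron-rich benzylic alcohol into bromide 9, which is too labile for chromatography and is therefore alkylated at once at sulfur by tetrahydrothiophene (SN2 sulfonium salt formation), the salt separating from acetone.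

Step 8
Reactants: 5 rac-4-bromo-2-methoxy-6-{1-[(4-methylphenyl)sulfonyl]-2-[(triisopropylsilyl)oxy]ethyl}phenol; 10 1-{3,5-dimethoxy-4-[(triisopropylsilyl)oxy]benzyl}tetrahydrothiophenium bromide
Product: 13 rac-trans-5-bromo-2-{3,5-dimethoxy-4-[(triisopropylsilyl)oxy]phenyl}-7-methoxy-3-{[(triisopropylsilyl)oxy]methyl}-2,3-dihydro-1-benzofuran, via ortho-quinone methide 11 (not isolated), via sulfonium ylide 12 (not isolated)
Conditions: Cs2CO3 (3 equiv), CH2Cl2, 0 °C to rt
Reagents that add atoms: none
Why: [4+1] annulation of an ortho-quinone methide with a sulfonium ylide, in which Cs2CO3 makes the phenoxide of 5 expel sulfinate to give 11 and deprotonates 10 to the semi-stabilised ylide 12, Michael addition of 12 to the exocyclic carbon of 11 forms C2–C3, and the re-aromatised phenoxide closes O1–C2 by 5-exo-tet SN2 displacement of tetrahydrothiophene through the betaine conformer with the aryl group anti to CH2OTIPS, so that C2 and C3 are set together as the racemic trans pair.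

Step 9
Reactants: 13 rac-trans-5-bromo-2-{3,5-dimethoxy-4-[(triisopropylsilyl)oxy]phenyl}-7-methoxy-3-{[(triisopropylsilyl)oxy]methyl}-2,3-dihydro-1-benzofuran; 14 (E)-tert-butyldimethyl{[3-(4,4,5,5-tetramethyl-1,3,2-dioxaborolan-2-yl)prop-2-en-1-yl]oxy}silane
Product: 15 rac-trans-5-[(E)-3-{[tert-butyl(dimethyl)silyl]oxy}prop-1-en-1-yl]-2-{3,5-dimethoxy-4-[(triisopropylsilyl)oxy]phenyl}-7-methoxy-3-{[(triisopropylsilyl)oxy]methyl}-2,3-dihydro-1-benzofuran
Conditions: Pd(dppf)Cl2 (5 mol %), K3PO4, 1,4-dioxane/H2O, 80 °C
Reagents that add atoms: none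
Why: Suzuki–Miyaura coupling, in which oxidative addition of the aryl bromide to zerovalent palladium (formed in situ from Pd(dppf)Cl2), transmetallation of the alkenyl boronate with retention of the E geometry and reductive elimination form C5–C7' without touching the two benzylic stereocentres or the hindered silyl ethers.

Step 10
Reactants: 15 rac-trans-5-[(E)-3-{[tert-butyl(dimethyl)silyl]oxy}prop-1-en-1-yl]-2-{3,5-dimethoxy-4-[(triisopropylsilyl)oxy]phenyl}-7-methoxy-3-{[(triisopropylsilyl)oxy]methyl}-2,3-dihydro-1-benzofuran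
Product: 16 rac-trans-4-{3-(hydroxymethyl)-5-[(E)-3-hydroxyprop-1-en-1-yl]-7-methoxy-2,3-dihydro-1-benzofuran-2-yl}-2,6-dimethoxyphenol (racemic diol)
Conditions: TBAF, AcOH, THF, 0 °C to rt
Reagents that add atoms: none
Why: Fluoride cleaves the aryl TIPS, alkyl TIPS and alkyl TBS ethers through pentacoordinate silicon, and the acetic acid buffer keeps the liberated syringyl phenol protonated so that the para-hydroxybenzylic ether at C2 cannot open to a para-quinone methide and lose the trans configuration.

Step 11
Reactants: 17 4-hydroxybenzoic acid; 18 vinyl acetate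
Product: 19 vinyl 4-hydroxybenzoate
Conditions: Pd(OAc)2 (5 mol %), KOH (10 mol %), vinyl acetate/THF, rt
Reagents that add atoms: none
Why: Transvinylation, in which Pd(OAc)2 (divalent palladium) activates vinyl acetate for oxypalladation by the carboxylate and β-acetate elimination releases the new vinyl ester, the large excess of vinyl acetate driving the exchange while the phenol, far less acidic than the carboxylic acid, is expected to stay free.

Step 12
Reactants: 16 rac-trans-4-{3-(hydroxymethyl)-5-[(E)-3-hydroxyprop-1-en-1-yl]-7-methoxy-2,3-dihydro-1-benzofuran-2-yl}-2,6-dimethoxyphenol; 19 vinyl 4-hydroxybenzoate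
Product: 21 quiquesetinerviusin B, via (2S,3R) cinnamyl mono-ester 20 (not isolated)
Conditions: immobilised Burkholderia cepacia lipase, 19 (3 equiv), t-BuOMe/2-MeTHF, 40 °C, stopped before half of the C9 hydroxyls are acylated; SiO2 chromatography
Reagents that add atoms: none
Why: The active-site serine of the lipase attacks vinyl ester 19, vinyl alcohol leaves and tautomerises to acetaldehyde (which makes the transfer irreversible), and the 4-hydroxybenzoyl-enzyme is then intercepted by an aliphatic hydroxyl bound in the alcohol pocket, first the exposed cinnamyl C9' hydroxyl (20) and then the C9 hydroxyl. The closest known reaction type is the lipase-catalysed acylative kinetic resolution of 2-substituted primary alcohols with vinyl esters, aromatic vinyl esters included, which are accepted but turn over slowly. No ring is closed; the two ester C–O bonds are the only bonds formed. No stereocentre is created: C2 and C3, locked trans in step 8, are selected as a pair, because the C9 hydroxyl lies one carbon from C3 and the chiral pocket should therefore acylate it in the (2S,3R) enantiomer much faster than in its mirror image, whereas the remote cinnamyl hydroxyl is esterified in both. Two selectivities are required, enantiomer recognition at C9 (secured by the stereocentre next to the CH2OH group and by stopping the run before half of these hydroxyls have reacted) and alcohol-over-phenol selectivity (secured by the enzyme, whose acyl-enzyme does not accept phenols, so the syringyl phenol and the phenol of the donor stay free without protection). The slow enantiomer should end as a mono-ester with one free primary hydroxyl, polar enough to be removed from the diester on silica.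

Compound list
1 | 5-bromo-2-hydroxy-3-methoxybenzaldehyde | COc1cc(Br)cc(C=O)c1O | starting material
2 | 4-bromo-2-ethenyl-6-methoxyphenol | COc1cc(Br)cc(C=C)c1O | intermediate
3 | rac-1-(5-bromo-2-hydroxy-3-methoxyphenyl)ethane-1,2-diol | COc1cc(Br)cc(C(O)CO)c1O | intermediate
4 | rac-4-bromo-2-{1-hydroxy-2-[(triisopropylsilyl)oxy]ethyl}-6-methoxyphenol | COc1cc(Br)cc(C(O)CO[Si](C(C)C)(C(C)C)C(C)C)c1O | intermediate
5 | rac-4-bromo-2-methoxy-6-{1-[(4-methylphenyl)sulfonyl]-2-[(triisopropylsilyl)oxy]ethyl}phenol | COc1cc(Br)cc(C(CO[Si](C(C)C)(C(C)C)C(C)C)S(=O)(=O)c2ccc(C)cc2)c1O | intermediate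
6 | syringaldehyde (4-hydroxy-3,5-dimethoxybenzaldehyde) | COc1cc(C=O)cc(OC)c1O | starting material
7 | 3,5-dimethoxy-4-[(triisopropylsilyl)oxy]benzaldehyde | COc1cc(C=O)cc(OC)c1O[Si](C(C)C)(C(C)C)C(C)C | intermediate
8 | {3,5-dimethoxy-4-[(triisopropylsilyl)oxy]phenyl}methanol | COc1cc(CO)cc(OC)c1O[Si](C(C)C)(C(C)C)C(C)C | intermediate
9 | 5-(bromomethyl)-1,3-dimethoxy-2-[(triisopropylsilyl)oxy]benzene (not isolated) | COc1cc(CBr)cc(OC)c1O[Si](C(C)C)(C(C)C)C(C)C | intermediate
10 | 1-{3,5-dimethoxy-4-[(triisopropylsilyl)oxy]benzyl}tetrahydrothiophenium bromide | COc1cc(C[S+]2CCCC2)cc(OC)c1O[Si](C(C)C)(C(C)C)C(C)C.[Br-] | intermediate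
11 | 4-bromo-2-methoxy-6-{2-[(triisopropylsilyl)oxy]ethylidene}cyclohexa-2,4-dien-1-one (ortho-quinone methide, not isolated) | COC1=CC(Br)=CC(=CCO[Si](C(C)C)(C(C)C)C(C)C)C1=O | intermediate
12 | {3,5-dimethoxy-4-[(triisopropylsilyl)oxy]phenyl}(tetrahydrothiophenium-1-yl)methanide (sulfonium ylide, not isolated) | COc1cc([CH-][S+]2CCCC2)cc(OC)c1O[Si](C(C)C)(C(C)C)C(C)C | intermediate
13 | rac-trans-5-bromo-2-{3,5-dimethoxy-4-[(triisopropylsilyl)oxy]phenyl}-7-methoxy-3-{[(triisopropylsilyl)oxy]methyl}-2,3-dihydro-1-benzofuran ((2S,3R) enantiomer drawn) | COc1cc([C@H]2Oc3c(OC)cc(Br)cc3[C@@H]2CO[Si](C(C)C)(C(C)C)C(C)C)cc(OC)c1O[Si](C(C)C)(C(C)C)C(C)C | intermediate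
14 | (E)-tert-butyldimethyl{[3-(4,4,5,5-tetramethyl-1,3,2-dioxaborolan-2-yl)prop-2-en-1-yl]oxy}silane | CC(C)(C)[Si](C)(C)OC/C=C/B1OC(C)(C)C(C)(C)O1 | starting material
15 | rac-trans-5-[(E)-3-{[tert-butyl(dimethyl)silyl]oxy}prop-1-en-1-yl]-2-{3,5-dimethoxy-4-[(triisopropylsilyl)oxy]phenyl}-7-methoxy-3-{[(triisopropylsilyl)oxy]methyl}-2,3-dihydro-1-benzofuran ((2S,3R) enantiomer drawn) | COc1cc([C@H]2Oc3c(OC)cc(/C=C/CO[Si](C)(C)C(C)(C)C)cc3[C@@H]2CO[Si](C(C)C)(C(C)C)C(C)C)cc(OC)c1O[Si](C(C)C)(C(C)C)C(C)C | intermediate
16 | rac-trans-4-{3-(hydroxymethyl)-5-[(E)-3-hydroxyprop-1-en-1-yl]-7-methoxy-2,3-dihydro-1-benzofuran-2-yl}-2,6-dimethoxyphenol (racemic diol, (2S,3R) enantiomer drawn) | COc1cc([C@H]2Oc3c(OC)cc(/C=C/CO)cc3[C@@H]2CO)cc(OC)c1O | intermediate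
17 | 4-hydroxybenzoic acid | O=C(O)c1ccc(O)cc1 | starting material
18 | vinyl acetate | C=COC(C)=O | starting material
19 | vinyl 4-hydroxybenzoate | C=COC(=O)c1ccc(O)cc1 | intermediate
20 | (E)-3-[(2S,3R)-2-(4-hydroxy-3,5-dimethoxyphenyl)-3-(hydroxymethyl)-7-methoxy-2,3-dihydro-1-benzofuran-5-yl]prop-2-en-1-yl 4-hydroxybenzoate (not isolated) | COc1cc([C@H]2Oc3c(OC)cc(/C=C/COC(=O)c4ccc(O)cc4)cc3[C@@H]2CO)cc(OC)c1O | intermediate
21 | quiquesetinerviusin B, the (2S,3R) bis(4-hydroxybenzoate) | COc1cc([C@H]2Oc3c(OC)cc(/C=C/COC(=O)c4ccc(O)cc4)cc3[C@@H]2COC(=O)c2ccc(O)cc2)cc(OC)c1O | target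

Total step count: 12. Longest linear sequence: 8 steps (steps 1, 2, 3, 4, 8, 9, 10, 12).

Steps most likely to fail

First, step 12. Enantiomer discrimination at C9 may be too weak, or acyl transfer too slow, with the bulky aromatic donor. The fallback separates resolution from esterification. Racemic diol 16 is acetylated with vinyl acetate 18 and Burkholderia cepacia lipase in t-BuOMe, the best-precedented donor for 2-substituted primary alcohols. The (2S,3R) diacetate F1 is separated from the mono-acetylated mirror-image material and methanolysed (K2CO3, MeOH, 0 °C) to the enantiopure (2S,3R) diol F2. F2 is then taken to full conversion with 19 and Candida antarctica lipase B at 50 °C, where only alcohol-over-phenol selectivity is asked of the enzyme, which returns to 21.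

Second, step 8. The alkyl-substituted quinone methide may tautomerise to the enol ether or oligomerise faster than the ylide adds, or the ylide may rearrange at the low stationary concentration that Cs2CO3 provides. The fallback replaces the transient acceptor by a stable, isolable one. Aldehyde 1 undergoes Henry condensation with nitromethane (NH4OAc, AcOH, 90 °C) to (E)-4-bromo-2-methoxy-6-(2-nitroethenyl)phenol F3. Michael addition of the ylide from 10 (Cs2CO3, CH2Cl2) at the benzylic carbon, followed by phenoxide displacement of tetrahydrothiophene, should give the trans 3-(nitromethyl)dihydrobenzofuran F4. NaNO2/AcOH in DMSO converts the primary nitro group into the trans 3-carboxylic acid F5, BH3·SMe2 reduces it to the trans 3-hydroxymethyl compound F6, and TIPSCl/imidazole returns to 13.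

Third, step 4. The acid may divert the benzylic cation into elimination toward the enol ether and a benzofuran, or strip the silyl ether. The fallback bypasses the sulfone and generates the quinone methide anionically. Diol mono-ether 4 is converted with Boc2O, iPr2NEt and DMAP (cat.) into the aryl tert-butyl carbonate F7. t-BuMgCl in THF at −78 °C forms the benzylic magnesium alkoxide, the Boc group migrates to the benzylic oxygen, and on warming the phenoxide expels tert-butyl carbonate to give 11. Ylide 12, pre-formed from 10 with KN(SiMe3)2, is present to trap it, which returns to 13.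

Further compounds
F1 | step 12 | (E)-3-[(2S,3R)-3-(acetoxymethyl)-2-(4-hydroxy-3,5-dimethoxyphenyl)-7-methoxy-2,3-dihydro-1-benzofuran-5-yl]prop-2-en-1-yl acetate | COc1cc([C@H]2Oc3c(OC)cc(/C=C/COC(C)=O)cc3[C@@H]2COC(C)=O)cc(OC)c1O
F2 | step 12 | 4-{(2S,3R)-3-(hydroxymethyl)-5-[(E)-3-hydroxyprop-1-en-1-yl]-7-methoxy-2,3-dihydro-1-benzofuran-2-yl}-2,6-dimethoxyphenol, single enantiomer | COc1cc([C@H]2Oc3c(OC)cc(/C=C/CO)cc3[C@@H]2CO)cc(OC)c1O
F3 | step 8 | (E)-4-bromo-2-methoxy-6-(2-nitroethenyl)phenol | COc1cc(Br)cc(/C=C/[N+](=O)[O-])c1O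
F4 | step 8 | rac-trans-5-bromo-2-{3,5-dimethoxy-4-[(triisopropylsilyl)oxy]phenyl}-7-methoxy-3-(nitromethyl)-2,3-dihydro-1-benzofuran ((2S,3R) enantiomer drawn) | COc1cc([C@H]2Oc3c(OC)cc(Br)cc3[C@@H]2C[N+](=O)[O-])cc(OC)c1O[Si](C(C)C)(C(C)C)C(C)C
F5 | step 8 | rac-trans-5-bromo-2-{3,5-dimethoxy-4-[(triisopropylsilyl)oxy]phenyl}-7-methoxy-2,3-dihydro-1-benzofuran-3-carboxylic acid ((2S,3S) enantiomer drawn, same spatial arrangement as 13) | COc1cc([C@H]2Oc3c(OC)cc(Br)cc3[C@@H]2C(=O)O)cc(OC)c1O[Si](C(C)C)(C(C)C)C(C)C
F6 | step 8 | rac-trans-(5-bromo-2-{3,5-dimethoxy-4-[(triisopropylsilyl)oxy]phenyl}-7-methoxy-2,3-dihydro-1-benzofuran-3-yl)methanol ((2S,3R) enantiomer drawn) | COc1cc([C@H]2Oc3c(OC)cc(Br)cc3[C@@H]2CO)cc(OC)c1O[Si](C(C)C)(C(C)C)C(C)C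
F7 | step 4 | rac-4-bromo-2-{1-hydroxy-2-[(triisopropylsilyl)oxy]ethyl}-6-methoxyphenyl tert-butyl carbonate | COc1cc(Br)cc(C(O)CO[Si](C(C)C)(C(C)C)C(C)C)c1OC(=O)OC(C)(C)C
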